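**Strategy.** Ring A of this labda-8,13-diene holds, at C3–C4, a CH2–CMe2 unit, i.e. an embedded isobutene. Ring A is therefore closed late by a radical [4+2] annulation: a ring B silyl dienol ether that already carries the C10 quaternary centre and a C1–C2 arm ending in a redox-active ester loses CO2, the C2 radical adds to isobutene (C2–C3) and the tertiary C4 radical closes onto C5 (C4–C5), with oxidative termination to a 6,9-ene-dione. The precursor comes from an asymmetric chiral-imine Michael addition. A C9 enol triflate, B-alkyl Suzuki coupling, α-face C7 hydroxylation and α-face C6 reduction then finish the target.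

Key step: step 7

Remark 1: bicyclic intermediates are numbered as labdanes (ring A = C1–C5 and C10, ring B = C5–C10, methyls on C4, C4, C8 and C10, side chain C11–C15 on C9); α is the face opposite the C10 methyl.
Remark 2: the chiral-imine Michael addition of step 1 is assumed to follow the facial sense known for 2-methylcyclohexanone, so that the (S)-amine gives the (S)-configured centre of 5.
Remark 3: compounds 1, 2, 3, 11, 15 and 18 are taken as purchased.

Step 1
Reactants: 1 (±)-7-methyl-1,4-dioxaspiro[4.5]decan-8-one; 2 (S)-1-phenylethylamine; 3 methyl acrylate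
Product: 5 methyl 3-[(7S)-7-methyl-8-oxo-1,4-dioxaspiro[4.5]decan-7-yl]propanoate, via ketimine 4 (not isolated)
Conditions: 2, TsOH (cat.), toluene, reflux with azeotropic removal of water; then 3, THF, 40 °C; then 20% aq AcOH, rt
Reagents that add atoms: water (O)
Why: Chiral-imine (secondary-enamine) asymmetric Michael addition: the more substituted enamine tautomer of 4 adds to the acrylate through a compact aza-ene-like transition state on the face anti to the phenyl group, which should set the quaternary centre (future C10) as S, and mild acid hydrolysis then releases the ketone and the amine.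

Step 2
Reactants: 5 methyl 3-[(7S)-7-methyl-8-oxo-1,4-dioxaspiro[4.5]decan-7-yl]propanoate
Product: 6 methyl 3-[(7S)-7,9-dimethyl-8-oxo-1,4-dioxaspiro[4.5]decan-7-yl]propanoate (mixture of C9 epimers)
Conditions: LiN(i-Pr)2, THF, −78 °C; MeI, −78 → −20 °C
Reagents that add atoms: iodomethane (CI)
Why: Kinetic ketone enolate alkylation: the base removes a proton from C9 of the spiro ring, the only enolisable position of the ketone (the ester is less acidic and untouched at −78 °C), and MeI installs the future C8 methyl, whose configuration is irrelevant because this carbon becomes sp2 in step 4.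

Step 3
Reactants: 6 methyl 3-[(7S)-7,9-dimethyl-8-oxo-1,4-dioxaspiro[4.5]decan-7-yl]propanoate
Product: 7 3-[(1S)-1,3-dimethyl-2,5-dioxocyclohexyl]propanoic acid (mixture of C3 epimers)
Conditions: LiOH, THF/H2O, rt; then 2 M HCl (pH 1), rt
Reagents that add atoms: lithium hydroxide ([Li+].[OH-]); water (O)
Why: Ester saponification followed by acid-catalysed acetal hydrolysis in one pot; the quaternary centre bears no hydrogen and cannot epimerise.

Step 4
Reactants: 7 3-[(1S)-1,3-dimethyl-2,5-dioxocyclohexyl]propanoic acid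
Product: 8 3-[(1S)-1,3-dimethyl-2,5-dioxocyclohex-3-en-1-yl]propanoic acid
Conditions: IBX, DMSO, 70 °C
Reagents that add atoms: none
Why: IBX dehydrogenation of a ketone to an enone: only the C3–C4 bond of the ring, flanked by both carbonyls, carries hydrogens on both carbons (C1 is quaternary), so a single ene-dione should form and the C3 epimers converge.

Step 5
Reactants: 8 3-[(1S)-1,3-dimethyl-2,5-dioxocyclohex-3-en-1-yl]propanoic acid
Product: 9 1,3-dioxoisoindolin-2-yl 3-[(1S)-1,3-dimethyl-2,5-dioxocyclohex-3-en-1-yl]propanoate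
Conditions: N-hydroxyphthalimide, N,N′-diisopropylcarbodiimide, DMAP (cat.), CH2Cl2, rt
Reagents that add atoms: N-hydroxyphthalimide (ON1C(=O)c2ccccc2C1=O)
Why: Carbodiimide esterification of the acid with N-hydroxyphthalimide gives the redox-active ester; no stereocentre is touched.

Step 6
Reactants: 9 1,3-dioxoisoindolin-2-yl 3-[(1S)-1,3-dimethyl-2,5-dioxocyclohex-3-en-1-yl]propanoate
Product: 10 1,3-dioxoisoindolin-2-yl 3-[(1S)-5-[(tert-butyldimethylsilyl)oxy]-1,3-dimethyl-2-oxocyclohexa-3,5-dien-1-yl]propanoate
Conditions: TBSOTf, Et3N, CH2Cl2, −78 → 0 °C; used directly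
Reagents that add atoms: tert-butyldimethylsilyl trifluoromethanesulfonate (CC(C)(C)[Si](C)(C)OS(=O)(=O)C(F)(F)F)
Why: Soft enolisation and O-silylation of an enone at its α′ carbon: C6 of the ring holds the only α-hydrogens of the ene-dione, so the cross-conjugated 5-silyloxy dienone forms regiospecifically and presents its C6 (future C5) as the acceptor carbon.

Step 7
Reactants: 10 1,3-dioxoisoindolin-2-yl 3-[(1S)-5-[(tert-butyldimethylsilyl)oxy]-1,3-dimethyl-2-oxocyclohexa-3,5-dien-1-yl]propanoate; 11 2-methylpropene (isobutene)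
Product: 12 (4aR,8aS)-2,5,5,8a-tetramethyl-4a,5,6,7,8,8a-hexahydronaphthalene-1,4-dione (cis-fused)
Conditions: fac-Ir(ppy)3 (1 mol %), 11 (condensed, ca. 50 equiv, at least 5 M), CH2Cl2, blue LEDs (450 nm), −20 °C, sealed tube; then aq NaHCO3
Reagents that add atoms: none
Why: Proposed new method: photoexcited fac-Ir(ppy)3 reduces the N-acyloxyphthalimide, which loses CO2 and phthalimide anion to give the primary C2 radical; this adds to the CH2 terminus of isobutene (C2–C3), the tertiary C4 radical attacks C5, the δ-terminus of the silyloxy dienone (C4–C5), and the resulting captodative O-silyl pentadienyl radical is oxidised by the tetravalent iridium complex to a silyloxocarbenium ion that gives up its silyl group to phthalimide anion, releasing the ene-dione and closing the catalytic cycle. The closest known reaction types are the Ir-photocatalysed decarboxylative alkylation of silyl enol ethers with redox-active esters (radical addition, oxidation, desilylation) and three-component radical–polar crossover carbofunctionalisations of alkenes; an unactivated 1,1-disubstituted alkene inserted between radical and silyl dienol ether has not been shown. Ring A closes in the 6-exo-trig mode (C4 radical onto C5=C6). C4 is not stereogenic; C5 is set by the C10 tether, which can deliver C4 only to the face of ring B on which it sits, so the kinetic product is the cis-fused 12, corrected in step 8. The step needs capture of the C2 radical by isobutene to outrun its transannular 6-endo addition to C7 and hydrogen abstraction, which a large excess of neat alkene, low temperature and the absence of a hydrogen donor should secure; C5 is the only alkene carbon the C4 radical can reach through a six-membered transition state, and addition to the C9 carbonyl is reversible.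

Step 8
Reactants: 12 (4aR,8aS)-2,5,5,8a-tetramethyl-4a,5,6,7,8,8a-hexahydronaphthalene-1,4-dione
Product: 13 (4aS,8aS)-2,5,5,8a-tetramethyl-4a,5,6,7,8,8a-hexahydronaphthalene-1,4-dione (trans-fused)
Conditions: DBU (0.2 equiv), CH2Cl2, rt
Reagents that add atoms: none
Why: Base-mediated epimerisation α to a ketone: C5–H is the only α-hydrogen of the C6 carbonyl, and reversible enolisation with reprotonation on the α-face, away from the axial C10 methyl, should convert 12 into the trans-fused decalin 13, expected to be the more stable isomer (5S).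

Step 9
Reactants: 13 (4aS,8aS)-2,5,5,8a-tetramethyl-4a,5,6,7,8,8a-hexahydronaphthalene-1,4-dione
Product: 14 (4aS,8aS)-2,5,5,8a-tetramethyl-4-oxo-3,4,4a,5,6,7,8,8a-octahydronaphthalen-1-yl trifluoromethanesulfonate
Conditions: LiBH(s-Bu)3, THF, −78 °C; then PhNTf2, −78 → 0 °C
Reagents that add atoms: N-phenylbis(trifluoromethanesulfonimide) (O=S(=O)(N(c1ccccc1)S(=O)(=O)C(F)(F)F)C(F)(F)F)
Why: Conjugate reduction with in situ enolate O-triflation: the bulky hydride should add to the unsubstituted C7 terminus of the ene-dione rather than to the methyl-bearing C8 or the two hindered carbonyls, which generates only the C9 enolate, trapped as the tetrasubstituted C8=C9 enol triflate.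

Step 10
Reactants: 15 (E)-3-methylpent-2-en-4-yn-1-ol
Product: 16 tert-butyldimethyl{[(E)-3-methylpent-2-en-4-yn-1-yl]oxy}silane
Conditions: TBSCl, imidazole, CH2Cl2, 0 °C → rt
Reagents that add atoms: tert-butylchlorodimethylsilane (CC(C)(C)[Si](C)(C)Cl)
Why: Standard silylation of a primary allylic alcohol; the E-alkene is untouched.

Step 11
Reactants: 16 tert-butyldimethyl{[(E)-3-methylpent-2-en-4-yn-1-yl]oxy}silane
Product: 17 tert-butyldimethyl{[(E)-3-methylpenta-2,4-dien-1-yl]oxy}silane
Conditions: H2 (1 atm), Pd/CaCO3 poisoned with Pb(OAc)2, quinoline, hexane, rt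
Reagents that add atoms: none
Why: Semihydrogenation of a terminal alkyne over poisoned palladium stops at the vinyl group and leaves the trisubstituted E-alkene unchanged.

Step 12
Reactants: 17 tert-butyldimethyl{[(E)-3-methylpenta-2,4-dien-1-yl]oxy}silane; 18 9-borabicyclo[3.3.1]nonane (9-BBN); 14 (4aS,8aS)-2,5,5,8a-tetramethyl-4-oxo-3,4,4a,5,6,7,8,8a-octahydronaphthalen-1-yl trifluoromethanesulfonate
Product: 20 (5S,10S)-15-[(tert-butyldimethylsilyl)oxy]labda-8,13E-dien-6-one, via alkylborane 19 (not isolated)
Conditions: 17, 18 (0.95 equiv), THF, 0 °C → rt; then 14, Pd(dppf)Cl2, AsPh3, Cs2CO3, DMF/THF/H2O, rt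
Reagents that add atoms: none
Why: Hydroboration then B-alkyl Suzuki–Miyaura coupling: 9-BBN adds to the monosubstituted alkene of the diene with boron on the terminal carbon (future C11), and the alkylborane couples with the enol triflate to form C9–C11 with retention of the C8=C9 and C13=C14 (E) alkenes.

Step 13
Reactants: 20 (5S,10S)-15-[(tert-butyldimethylsilyl)oxy]labda-8,13E-dien-6-one
Product: 21 (5S,7S,10S)-15-[(tert-butyldimethylsilyl)oxy]-7α-hydroxylabda-8,13E-dien-6-one
Conditions: KN(SiMe3)2, THF, −78 °C; 2-(phenylsulfonyl)-3-phenyloxaziridine, −78 °C; AcOH quench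
Reagents that add atoms: 2-(phenylsulfonyl)-3-phenyloxaziridine (O=S(=O)(N1OC1c1ccccc1)c1ccccc1)
Why: Enolate hydroxylation with an N-sulfonyloxaziridine: deprotonation occurs at C7 (α to the ketone and allylic) and the bulky oxidant should attack the dienolate α-carbon from the α-face, because the β-face is shielded by the axial C10 and 4β methyls, setting 7α-OH (7S).

Step 14
Reactants: 21 (5S,7S,10S)-15-[(tert-butyldimethylsilyl)oxy]-7α-hydroxylabda-8,13E-dien-6-one
Product: 22 (5S,6S,7S,10S)-15-[(tert-butyldimethylsilyl)oxy]labda-8,13E-diene-6β,7α-diol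
Conditions: Me4NBH(OAc)3, MeCN/AcOH, −20 °C
Reagents that add atoms: none
Why: Hydroxyl-directed triacetoxyborohydride reduction (Saksena–Evans type): the 7α-hydroxyl binds boron and delivers hydride intramolecularly to the α-face of C6, which is also the face not blocked by the two axial methyls, so the 6β-alcohol (6S, trans diol) should result.

Step 15
Reactants: 22 (5S,6S,7S,10S)-15-[(tert-butyldimethylsilyl)oxy]labda-8,13E-diene-6β,7α-diol
Product: 23 (5S,6S,7S,10S)-15-[(tert-butyldimethylsilyl)oxy]-7α-[(triethylsilyl)oxy]labda-8,13E-dien-6β-ol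
Conditions: Et3SiCl, imidazole, CH2Cl2, 0 °C
Reagents that add atoms: chlorotriethylsilane (CC[Si](Cl)(CC)CC)
Why: Selective silylation: the allylic 7α-hydroxyl reacts, while the axial 6β-hydroxyl, flanked by the 1,3-diaxial C4 and C10 methyls, is too hindered for Et3SiCl/imidazole at 0 °C.

Step 16
Reactants: 23 (5S,6S,7S,10S)-15-[(tert-butyldimethylsilyl)oxy]-7α-[(triethylsilyl)oxy]labda-8,13E-dien-6β-ol
Product: 24 (5S,6S,7S,10S)-15-[(tert-butyldimethylsilyl)oxy]-7α-[(triethylsilyl)oxy]labda-8,13E-dien-6β-yl 3-methylbutanoate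
Conditions: 3-methylbutanoyl chloride, DMAP, pyridine, CH2Cl2, 40 °C
Reagents that add atoms: 3-methylbutanoyl chloride (CC(C)CC(Cl)=O)
Why: DMAP-catalysed acylation under forcing conditions esterifies the one remaining free hydroxyl, the hindered 6β-OH, with retention of configuration.

Step 17
Reactants: 24 (5S,6S,7S,10S)-15-[(tert-butyldimethylsilyl)oxy]-7α-[(triethylsilyl)oxy]labda-8,13E-dien-6β-yl 3-methylbutanoate
Product: 25 (5S,6S,7S,10S)-7α,15-dihydroxylabda-8,13E-dien-6β-yl 3-methylbutanoate (CNP0173680.1)
Conditions: HF·pyridine, pyridine/THF, 0 °C → rt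
Reagents that add atoms: none
Why: Fluoride-mediated cleavage of both silyl ethers with buffered HF·pyridine, conditions under which the ester, the allylic alcohols and the alkenes should survive and no stereocentre is touched.

**Compound list**
1 | (±)-7-methyl-1,4-dioxaspiro[4.5]decan-8-one | CC1CC2(CCC1=O)OCCO2 | starting material
2 | (S)-1-phenylethylamine | C[C@H](N)c1ccccc1 | starting material
3 | methyl acrylate | C=CC(=O)OC | starting material
4 | N-[(S)-1-phenylethyl] ketimine of 1 (in equilibrium with its secondary enamine) | CC1CC2(CCC1=N[C@@H](C)c1ccccc1)OCCO2 | intermediate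
5 | methyl 3-[(7S)-7-methyl-8-oxo-1,4-dioxaspiro[4.5]decan-7-yl]propanoate | COC(=O)CC[C@@]1(C)CC2(OCCO2)CCC1=O | intermediate
6 | methyl 3-[(7S)-7,9-dimethyl-8-oxo-1,4-dioxaspiro[4.5]decan-7-yl]propanoate (C9 epimers) | COC(=O)CC[C@@]1(C)CC2(OCCO2)CC(C)C1=O | intermediate
7 | 3-[(1S)-1,3-dimethyl-2,5-dioxocyclohexyl]propanoic acid (C3 epimers) | OC(=O)CC[C@@]1(C)CC(=O)CC(C)C1=O | intermediate
8 | 3-[(1S)-1,3-dimethyl-2,5-dioxocyclohex-3-en-1-yl]propanoic acid | OC(=O)CC[C@@]1(C)CC(=O)C=C(C)C1=O | intermediate
9 | 1,3-dioxoisoindolin-2-yl 3-[(1S)-1,3-dimethyl-2,5-dioxocyclohex-3-en-1-yl]propanoate | O=C(CC[C@@]1(C)CC(=O)C=C(C)C1=O)ON1C(=O)c2ccccc2C1=O | intermediate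
10 | 1,3-dioxoisoindolin-2-yl 3-[(1S)-5-[(tert-butyldimethylsilyl)oxy]-1,3-dimethyl-2-oxocyclohexa-3,5-dien-1-yl]propanoate | O=C(CC[C@@]1(C)C=C(O[Si](C)(C)C(C)(C)C)C=C(C)C1=O)ON1C(=O)c2ccccc2C1=O | intermediate
11 | 2-methylpropene (isobutene) | CC(C)=C | starting material
12 | (4aR,8aS)-2,5,5,8a-tetramethyl-4a,5,6,7,8,8a-hexahydronaphthalene-1,4-dione (cis-fused) | CC1=CC(=O)[C@@H]2C(C)(C)CCC[C@]2(C)C1=O | intermediate
13 | (4aS,8aS)-2,5,5,8a-tetramethyl-4a,5,6,7,8,8a-hexahydronaphthalene-1,4-dione (trans-fused) | CC1=CC(=O)[C@H]2C(C)(C)CCC[C@]2(C)C1=O | intermediate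
14 | (4aS,8aS)-2,5,5,8a-tetramethyl-4-oxo-3,4,4a,5,6,7,8,8a-octahydronaphthalen-1-yl trifluoromethanesulfonate | CC1=C(OS(=O)(=O)C(F)(F)F)[C@@]2(C)CCCC(C)(C)[C@@H]2C(=O)C1 | intermediate
15 | (E)-3-methylpent-2-en-4-yn-1-ol | C#C/C(C)=C/CO | starting material
16 | tert-butyldimethyl{[(E)-3-methylpent-2-en-4-yn-1-yl]oxy}silane | C#C/C(C)=C/CO[Si](C)(C)C(C)(C)C | intermediate
17 | tert-butyldimethyl{[(E)-3-methylpenta-2,4-dien-1-yl]oxy}silane | C=C/C(C)=C/CO[Si](C)(C)C(C)(C)C | intermediate
18 | 9-borabicyclo[3.3.1]nonane (9-BBN) | C1CC2CCCC(C1)B2 | starting material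
19 | 9-[(E)-5-[(tert-butyldimethylsilyl)oxy]-3-methylpent-3-en-1-yl]-9-borabicyclo[3.3.1]nonane | C1CC2CCCC(C1)B2CC/C(C)=C/CO[Si](C)(C)C(C)(C)C | intermediate
20 | (5S,10S)-15-[(tert-butyldimethylsilyl)oxy]labda-8,13E-dien-6-one | CC1=C(CC/C(C)=C/CO[Si](C)(C)C(C)(C)C)[C@@]2(C)CCCC(C)(C)[C@@H]2C(=O)C1 | intermediate
21 | (5S,7S,10S)-15-[(tert-butyldimethylsilyl)oxy]-7α-hydroxylabda-8,13E-dien-6-one | CC1=C(CC/C(C)=C/CO[Si](C)(C)C(C)(C)C)[C@@]2(C)CCCC(C)(C)[C@@H]2C(=O)[C@H]1O | intermediate
22 | (5S,6S,7S,10S)-15-[(tert-butyldimethylsilyl)oxy]labda-8,13E-diene-6β,7α-diol | CC1=C(CC/C(C)=C/CO[Si](C)(C)C(C)(C)C)[C@@]2(C)CCCC(C)(C)[C@@H]2[C@H](O)[C@H]1O | intermediate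
23 | (5S,6S,7S,10S)-15-[(tert-butyldimethylsilyl)oxy]-7α-[(triethylsilyl)oxy]labda-8,13E-dien-6β-ol | CC1=C(CC/C(C)=C/CO[Si](C)(C)C(C)(C)C)[C@@]2(C)CCCC(C)(C)[C@@H]2[C@H](O)[C@H]1O[Si](CC)(CC)CC | intermediate
24 | (5S,6S,7S,10S)-15-[(tert-butyldimethylsilyl)oxy]-7α-[(triethylsilyl)oxy]labda-8,13E-dien-6β-yl 3-methylbutanoate | CC1=C(CC/C(C)=C/CO[Si](C)(C)C(C)(C)C)[C@@]2(C)CCCC(C)(C)[C@@H]2[C@H](OC(=O)CC(C)C)[C@H]1O[Si](CC)(CC)CC | intermediate
25 | (5S,6S,7S,10S)-7α,15-dihydroxylabda-8,13E-dien-6β-yl 3-methylbutanoate | CC1=C(CC/C(C)=C/CO)[C@@]2(C)CCCC(C)(C)[C@@H]2[C@H](OC(=O)CC(C)C)[C@H]1O | target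

**Step count.** Total: 17 steps. Longest linear sequence: 15 steps (steps 1–9 and 12–17); steps 10–11 prepare the side-chain fragment.

**Steps most likely to fail**

Step 7 (bears "Proposed new method:"). The C2 radical may be consumed before it meets isobutene, by transannular 6-endo addition to C7 of its own dienone or by hydrogen abstraction. The tertiary radical may add further isobutene before ring closure, and the 2,4-cyclohexadienone may be lost through sensitised photochemical ring opening. The fallback forms the two bonds one after the other with known chemistry and sets out from 9. A nickel-catalysed decarboxylative alkenylation of the redox-active ester (Ni(acac)2, 2,2′-bipyridine, (2-methylprop-1-en-1-yl)zinc chloride, THF/DMF, rt) makes the C2–C3 bond alone and should give (6S)-2,6-dimethyl-6-(4-methylpent-3-en-1-yl)cyclohex-2-ene-1,4-dione F1. A proton-initiated cation–olefin cyclisation (TfOH, CH2Cl2, −40 °C) then closes C4–C5: Markovnikov protonation of the trisubstituted alkene gives the C4 cation, which the C6 enol, enolisable only towards C5, should capture. The fallback comes back to the route at 12 (as a mixture with 13), which enters step 8.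

Step 8. The equilibration may stop short of the trans isomer if the cis-fused ene-dione is not sufficiently less stable, and the amidine base may add to the ene-dione in a conjugate sense. The fallback replaces thermodynamic control by kinetic protonation of an isolated enol derivative and sets out from 12. Silylation (TBSOTf, Et3N, CH2Cl2, −78 °C) gives (8aS)-4-[(tert-butyldimethylsilyl)oxy]-2,5,5,8a-tetramethyl-6,7,8,8a-tetrahydronaphthalen-1(5H)-one F2, in which C5 is sp2. Low-temperature protodesilylation (Bu4NF, AcOH, THF, −78 °C) should then deliver the proton to the α-face of C5, opposite the axial C10 methyl. The fallback comes back at 13.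

Step 9. The hydride may be delivered to the wrong enone terminus or to a carbonyl, and proton exchange between the hindered C9 enolate and the C6 ketone may scramble the enolate before O-sulfonylation. The fallback separates reduction from triflation and sets out from 13. Catalytic 1,4-hydrosilylation (Et3SiH, RhCl(PPh3)3, benzene, 50 °C) places hydrogen on C7 and silicon on O9 and gives the isolable (4aS,8aS)-3,4a,8,8-tetramethyl-4-[(triethylsilyl)oxy]-4a,5,6,7,8,8a-hexahydronaphthalen-1(2H)-one F3. This is converted regiospecifically into the enol triflate with CsF and PhNTf2 (DME, rt). The fallback comes back at 14.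

**Further compounds**
F1 | step 7 | (6S)-2,6-dimethyl-6-(4-methylpent-3-en-1-yl)cyclohex-2-ene-1,4-dione | CC(C)=CCC[C@@]1(C)CC(=O)C=C(C)C1=O
F2 | step 8 | (8aS)-4-[(tert-butyldimethylsilyl)oxy]-2,5,5,8a-tetramethyl-6,7,8,8a-tetrahydronaphthalen-1(5H)-one | CC1=CC(O[Si](C)(C)C(C)(C)C)=C2C(C)(C)CCC[C@]2(C)C1=O
F3 | step 9 | (4aS,8aS)-3,4a,8,8-tetramethyl-4-[(triethylsilyl)oxy]-4a,5,6,7,8,8a-hexahydronaphthalen-1(2H)-one | CC1=C(O[Si](CC)(CC)CC)[C@@]2(C)CCCC(C)(C)[C@@H]2C(=O)C1
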